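## Retrosynthetic overview
- The (2S)-flavanone is opened at two bonds at once, O1–C2 (oxa-Michael) and C4a–C5 (Claisen). This gives an acyclic 3,5,7-triketo ester that already carries both prenyl groups.
- The triketo ester is cut at C4a–C8a (crossed Claisen) into 4-hydroxybenzalacetone and dimethyl 2,4-diprenyl-3-oxoglutarate.
- The diprenyl oxoglutarate comes from dimethyl acetonedicarboxylate and two prenyl bromides, so both prenyl groups are placed before any ring exists.
- Ring order: ring B is bought. Ring A (carbocycle) and then ring C (pyranone) close in one catalytic operation, and the ring C closure sets C2.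

Of the commercial quinine- and quinidine-derived epi-9-amino thioureas, the pseudo-enantiomer that gives the (2S) product is chosen by trial under identical conditions.

Prenyl = 3-methylbut-2-en-1-yl.

## Route

**Step 1**
Reactants: 1 dimethyl 3-oxopentanedioate (dimethyl 1,3-acetonedicarboxylate); 2 1-bromo-3-methylbut-2-ene (prenyl bromide, 2 equiv)
Product: 3 dimethyl 2,4-bis(3-methylbut-2-en-1-yl)-3-oxopentanedioate (dl/meso and keto/enol mixture)
Conditions: NaH (1.05 equiv), THF, 0 °C, then 2 (1.0 equiv), rt; second NaH (1.05 equiv) and second 2 (1.0 equiv) in the same flask, rt, 12 h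
Reagents that add atoms: none
Why: This is a sequential SN2 C-alkylation of a β-keto diester enolate, in which the second equivalent of base removes the more acidic and less hindered proton of the untouched CH2, so the second prenyl goes to C4 (2,4- and not 2,2-pattern), and the two stereocentres do not matter because both become sp2 later.

**Step 2**
Reactants: 3 dimethyl 2,4-bis(3-methylbut-2-en-1-yl)-3-oxopentanedioate; 4 (E)-4-(4-hydroxyphenyl)but-3-en-2-one (4-hydroxybenzalacetone)
Product: 5 methyl (8E)-9-(4-hydroxyphenyl)-2,4-bis(3-methylbut-2-en-1-yl)-3,5,7-trioxonon-8-enoate (diastereomer and keto/enol mixture)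
Conditions: (a) 4 (2.0 equiv), LDA (4.0 equiv), THF/DMPU, −78 °C; (b) 3 (1.0 equiv), LDA (1.0 equiv), THF, −78 °C; b into a, −78 → −10 °C; inverse quench into 1 M HCl/EtOAc, 0 °C; short SiO2 plug, use at once (excess 4 recovered)
Reagents that add atoms: none
Why: In this crossed Claisen condensation the kinetic dienolate of the phenoxide of 4 (no longer a Michael acceptor) attacks the one ester of 3 that is not conjugated to its protecting mono-enolate, much as acetoacetate dianion attacks acetoacetate mono-anion, and the second equivalent of enolate deprotonates the more acidic product so that it stays an unreactive polyanion until the cold acid quench.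

**Step 3**
Reactants: 5 methyl (8E)-9-(4-hydroxyphenyl)-2,4-bis(3-methylbut-2-en-1-yl)-3,5,7-trioxonon-8-enoate
Product: 7 (2S)-5,7-dihydroxy-2-(4-hydroxyphenyl)-6,8-bis(3-methylbut-2-en-1-yl)chroman-4-one [(2S)-6,8-diprenylnaringenin], via 3′,5′-diprenylnaringenin chalcone 6 (not isolated)
Conditions: quinine- or quinidine-derived epi-9-amino N-[3,5-bis(trifluoromethyl)phenyl]thiourea (15 mol %, the pseudo-enantiomer that delivers 2S), 4 Å MS, toluene (0.05 M), Ar, 10 °C, 48 h; SiO2 plug to remove the amine; recrystallise (toluene/heptane) to raise ee
Reagents that add atoms: none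
Why: Proposed new method: the quinuclidine nitrogen deprotonates the most acidic C6 methylene of 5, whose carbon attacks the C1 methyl ester in a 6-exo-trig Claisen (Dieckmann-type) closure made irreversible by loss of methanol and tautomerisation to the phloroglucinol ring A (the competing C2→C7 aldol would create a quaternary carbon and cannot aromatise), and the same catalyst then binds the carbonyl of chalcone 6 through its thiourea while its amine activates one of the two equivalent ortho-phenols for a 6-endo-trig oxa-Michael addition to the Si face of C-β, closing ring C and setting C2 as (S); the closest known reaction types are the mild-base biomimetic Claisen cyclisation of 3,5,7-triketo esters to acylphloroglucinols and the cinchona-thiourea-catalysed asymmetric oxa-Michael cyclisation of 2′-hydroxychalcones to flavanones.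

## Compound list
1 | dimethyl 3-oxopentanedioate | COC(=O)CC(=O)CC(=O)OC | starting material
2 | 1-bromo-3-methylbut-2-ene (prenyl bromide) | CC(C)=CCBr | starting material
3 | dimethyl 2,4-bis(3-methylbut-2-en-1-yl)-3-oxopentanedioate (dl/meso mixture) | COC(=O)C(CC=C(C)C)C(=O)C(CC=C(C)C)C(=O)OC | intermediate
4 | (E)-4-(4-hydroxyphenyl)but-3-en-2-one | CC(=O)/C=C/c1ccc(O)cc1 | starting material
5 | methyl (8E)-9-(4-hydroxyphenyl)-2,4-bis(3-methylbut-2-en-1-yl)-3,5,7-trioxonon-8-enoate (diastereomer mixture) | COC(=O)C(CC=C(C)C)C(=O)C(CC=C(C)C)C(=O)CC(=O)/C=C/c1ccc(O)cc1 | intermediate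
6 | (E)-3-(4-hydroxyphenyl)-1-[2,4,6-trihydroxy-3,5-bis(3-methylbut-2-en-1-yl)phenyl]prop-2-en-1-one (not isolated) | CC(C)=CCc1c(O)c(CC=C(C)C)c(O)c(C(=O)/C=C/c2ccc(O)cc2)c1O | intermediate
7 | (2S)-6,8-diprenylnaringenin | CC(C)=CCc1c(O)c(CC=C(C)C)c2c(c1O)C(=O)C[C@@H](c1ccc(O)cc1)O2 | target

## Step count and risks
Total step count: 3. Longest linear sequence: 3 (1 → 3 → 5 → 7).

**Step 3, the double cyclisation, is the most likely to fail.**
- The amine may be too weak to drive the Claisen closure cleanly, so 5 could derail to the 4-hydroxy-2-pyrone or to an intramolecular Michael adduct.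
- The ee of the oxa-Michael closure of an unactivated 2′,6′-dihydroxychalcone may be moderate. It can also erode through the reversible ring opening.
- The fallback sets out from 3 and moves the stereo-defining event to a C–C bond formation.
- The crossed Claisen is run with the kinetic lithium enolate of commercial (E)-4-methoxybut-3-en-2-one. This gives methyl (8E)-9-methoxy-2,4-bis(3-methylbut-2-en-1-yl)-3,5,7-trioxonon-8-enoate F6.
- No stereocentre is at stake, so F6 can be forced with Mg(OMe)2 in MeOH and then acidified. Claisen aromatisation and oxa-Michael addition/β-elimination of methanol again close both rings in one flask. The product is 5,7-dihydroxy-6,8-bis(3-methylbut-2-en-1-yl)-4H-chromen-4-one F7.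
- A rhodium(I)-catalysed asymmetric 1,4-addition of 4-hydroxyphenylboronic acid then sets C2. It uses an electron-poor atropisomeric bisphosphine (the antipode that delivers S) in toluene/water at rt. It comes back to the route at 7.

**Step 2, the crossed Claisen, is second.**
- Proton transfer from the mono-enolate of 3 to the ketone enolate can park 3 as an unreactive dianion.
- Regenerated 4 can also act as a Michael acceptor.
- The fallback sets out from 2 and reverses the polarity, so that the electrophile is a non-enolisable ester.
- The dianion of methyl acetoacetate (LDA, 2 equiv) is alkylated in one pot with two equivalents of 2, first at the γ- and then at the α-carbon. This gives methyl 7-methyl-2-(3-methylbut-2-en-1-yl)-3-oxooct-6-enoate F4.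
- The dianion of F4 is acetylated at the γ-carbon with N-methoxy-N-methylacetamide. This gives methyl 2,4-bis(3-methylbut-2-en-1-yl)-3,5-dioxohexanoate F5.
- The terminal methyl carbanion of the trianion of F5 (LDA, 3 equiv) is acylated by the lithium phenoxide of methyl (E)-4-hydroxycinnamate. This comes back to the route at 5.

**Step 1, the double prenylation, is third.**
- 2,2-Dialkylation, trialkylation and O-alkylation can contaminate 3, and the isomers are hard to separate.
- The fallback sets out from 2 and builds the central ketone from two halves that each already carry exactly one prenyl group.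
- Dimethyl malonate is monoalkylated with 2 (NaH, THF) to dimethyl 2-(3-methylbut-2-en-1-yl)malonate F1.
- One equivalent of KOH in MeOH gives 2-(methoxycarbonyl)-5-methylhex-4-enoic acid F2.
- Half of F2 is activated with carbonyldiimidazole to methyl 2-(1H-imidazole-1-carbonyl)-5-methylhex-4-enoate F3. The other half is used as its magnesium salt (MgCl2, Et3N).
- The decarboxylative Claisen (Masamune–Brooks) coupling of the two halves comes back to the route at 3.

## Further compounds
F1 | step 1 | dimethyl 2-(3-methylbut-2-en-1-yl)malonate | COC(=O)C(CC=C(C)C)C(=O)OC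
F2 | step 1 | 2-(methoxycarbonyl)-5-methylhex-4-enoic acid | COC(=O)C(CC=C(C)C)C(=O)O
F3 | step 1 | methyl 2-(1H-imidazole-1-carbonyl)-5-methylhex-4-enoate | COC(=O)C(CC=C(C)C)C(=O)n1ccnc1
F4 | step 2 | methyl 7-methyl-2-(3-methylbut-2-en-1-yl)-3-oxooct-6-enoate | COC(=O)C(CC=C(C)C)C(=O)CCC=C(C)C
F5 | step 2 | methyl 2,4-bis(3-methylbut-2-en-1-yl)-3,5-dioxohexanoate | COC(=O)C(CC=C(C)C)C(=O)C(CC=C(C)C)C(C)=O
F6 | step 3 | methyl (8E)-9-methoxy-2,4-bis(3-methylbut-2-en-1-yl)-3,5,7-trioxonon-8-enoate | COC(=O)C(CC=C(C)C)C(=O)C(CC=C(C)C)C(=O)CC(=O)/C=C/OC
F7 | step 3 | 5,7-dihydroxy-6,8-bis(3-methylbut-2-en-1-yl)-4H-chromen-4-one | CC(C)=CCc1c(O)c(CC=C(C)C)c2occc(=O)c2c1O
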